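**Retrosynthetic overview**

1. Last cuts: the two phenol benzyl ethers; then, together, the aryl–CH2 bond from C6 of the dihydrobenzofuran to the CH2 on tetrahydrofuran C4 and the ring bond C5–C4 of the tetrahydrofuran (OCH2 carbon to the ring carbon bearing the arylmethyl group). One metallaphotoredox cascade makes both bonds.
2. Enabling feature: ring oxygen O1 sits on benzylic C2, so an O1–CH2 radical (C5) lies 5-exo to C4. The CH2OH on C3 is cis to the arylmethyl CH2 on C4, so its oxygen and that CH2 carbon can be tied through boron into a 5,6-dihydro-2H-1,2-oxaborinine (O–B–CH=C4). This temporary ring makes C4 the β-carbon of an alkenylboronate, forces cis fusion (= 3,4-cis) and leaves an α-boryl radical for arylation by the bromide at dihydrobenzofuran C6, a position flanked by two CH groups.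
3. Tetrahydrofuran half: C2 and C3 come from an anti-selective iridium-catalysed (hydroxymethyl)allylation of O-benzylisovanillin; C5 enters as a carboxymethyl ether on O1 (CO2H as traceless radical precursor); the oxaborinine is built by boron-tethered ring-closing metathesis.
4. Dihydrobenzofuran half: 4-bromo-2,6-dimethoxybenzaldehyde is converted into an aryldiazoacetate carrying the guaiacyl CH2–O group; enantioselective dirhodium C–H insertion closes the furan ring (cis), epimerisation gives trans, reduction gives the CH2OH.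
5. Ring order: furan ring of the dihydrobenzofuran (step 9), temporary oxaborinine (step 4), tetrahydrofuran (step 13); the boron ring is excised by protodeboronation (step 14) and the benzyl ethers go last (step 15).

Key step: step 13

Assumption: the sense of induction of the chiral iridium catalyst (step 1) is assigned by analogy with simple aryl substrates; both catalyst enantiomers are available and the antipode would be used if the sense proved opposite. The chiral dirhodium catalyst (step 9), also available in both forms, is used as the enantiomer that delivers the drawn configuration.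

**Route**

Step 1
Reactants: 1 3-(benzyloxy)-4-methoxybenzaldehyde; 2 4-ethenyl-1,3-dioxolan-2-one (vinyl ethylene carbonate, racemic)
Product: 3 (1R,2S)-1-[3-(benzyloxy)-4-methoxyphenyl]-2-ethenylpropane-1,3-diol
Conditions: [Ir(cod)Cl]2 (2.5 mol%), (R)-SEGPHOS (5 mol%), 4-chloro-3-nitrobenzoic acid (10 mol%), K3PO4 (5 mol%), i-PrOH (2 equiv), THF, 90 °C
Reagents that add atoms: none
Why: Iridium-catalysed transfer-hydrogenative carbonyl (hydroxymethyl)allylation, in which the carbonate is ionised with loss of CO2 to an (E)-σ-allyliridium species that adds to the aldehyde through a closed chair transition state, so that the anti relationship (the later 2,3-trans pair of the tetrahydrofuran) comes from the chair and the absolute configuration of both new centres from the chiral bisphosphine.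

Step 2
Reactants: 3 (1R,2S)-1-[3-(benzyloxy)-4-methoxyphenyl]-2-ethenylpropane-1,3-diol
Product: 4 (1R,2S)-1-[3-(benzyloxy)-4-methoxyphenyl]-2-{[bis(4-methoxyphenyl)(phenyl)methoxy]methyl}but-3-en-1-ol
Conditions: 4,4'-dimethoxytrityl chloride (1.1 equiv), pyridine, 0 °C to rt
Reagents that add atoms: 4,4'-dimethoxytrityl chloride, COc1ccc(cc1)C(Cl)(c1ccccc1)c1ccc(OC)cc1
Why: Tritylation is selective for the primary hydroxyl over the hindered secondary benzylic one on steric grounds, which leaves only the benzylic oxygen free for alkylation.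

Step 3
Reactants: 4 (1R,2S)-1-[3-(benzyloxy)-4-methoxyphenyl]-2-{[bis(4-methoxyphenyl)(phenyl)methoxy]methyl}but-3-en-1-ol; 5 bromoacetic acid
Product: 7 {[(1R,2S)-1-[3-(benzyloxy)-4-methoxyphenyl]-2-(hydroxymethyl)but-3-en-1-yl]oxy}acetic acid, via dimethoxytrityl ether acid 6 (not isolated)
Conditions: NaH (3.5 equiv), THF, 0 °C to rt; then AcOH/H2O 4:1, rt
Reagents that add atoms: none
Why: Williamson ether synthesis between the sodium alkoxide and bromoacetate puts the carboxymethyl group (the future OCH2 ring carbon plus a traceless carboxyl) on the benzylic oxygen without touching a stereocentre, and the base-stable, non-migrating dimethoxytrityl ether is then cleaved by aqueous acetic acid, which is too weak to ionise the benzylic ether.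

Step 4
Reactants: 7 {[(1R,2S)-1-[3-(benzyloxy)-4-methoxyphenyl]-2-(hydroxymethyl)but-3-en-1-yl]oxy}acetic acid; 8 dibutyl ethenylboronate
Product: 11 {(R)-[3-(benzyloxy)-4-methoxyphenyl][(5S)-2-hydroxy-5,6-dihydro-2H-1,2-oxaborinin-5-yl]methoxy}acetic acid, via mixed vinylboronic ester 9 (not isolated), via cyclic butyl boronate 10 (not isolated)
Conditions: 8 (1.5 equiv), CH2Cl2, 40 °C; second-generation Grubbs catalyst (H2IMes)(PCy3)Cl2Ru=CHPh (5 mol%), CH2Cl2, 40 °C; aqueous work-up at pH 5
Reagents that add atoms: water, O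
Why: Boron-tethered ring-closing metathesis, in which the primary alcohol exchanges onto the vinylboronate and the ruthenium carbene closes the six-membered ring between the B-vinyl and C-vinyl groups with loss of ethene, should give the ring (Z)-alkenylboronic hemiester without touching a stereocentre.

Step 5
Reactants: 12 4-bromo-2,6-dimethoxybenzaldehyde
Product: 13 4-bromo-2-hydroxy-6-methoxybenzaldehyde
Conditions: BCl3 (1.2 equiv), CH2Cl2, −78 to 0 °C; H2O
Reagents that add atoms: none
Why: Chelation-controlled mono-demethylation, in which BCl3 bound to the aldehyde oxygen cleaves one ortho methyl ether and the aryloxyboron chelate so formed shields the second one, the aryl bromide being inert.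

Step 6
Reactants: 13 4-bromo-2-hydroxy-6-methoxybenzaldehyde; 14 [4-(benzyloxy)-3-methoxyphenyl]methanol
Product: 15 2-{[4-(benzyloxy)-3-methoxyphenyl]methoxy}-4-bromo-6-methoxybenzaldehyde
Conditions: PPh3, DIAD, THF, 0 °C to rt
Reagents that add atoms: none
Why: Mitsunobu reaction of the acidic ortho-formyl phenol with the primary benzylic alcohol gives the aryl benzyl ether under neutral conditions that spare the aldehyde and the bromide.

Step 7
Reactants: 15 2-{[4-(benzyloxy)-3-methoxyphenyl]methoxy}-4-bromo-6-methoxybenzaldehyde; 16 ethyl diazoacetate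
Product: 17 ethyl (2Z)-2-(2-{[4-(benzyloxy)-3-methoxyphenyl]methoxy}-4-bromo-6-methoxyphenyl)-3-hydroxyprop-2-enoate
Conditions: HBF4·OEt2 (10 mol%), CH2Cl2, −78 °C; cold aq. NaHCO3 quench
Reagents that add atoms: none
Why: Acid-catalysed addition of the diazoester to the aldehyde followed by loss of N2 with 1,2-shift of the electron-rich aryl group (a Roskamp-type homologation diverted to aryl migration) gives the 2-aryl-3-hydroxyacrylate, the low temperature and catalytic acid being chosen to spare the 4-alkoxybenzyl ether.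

Step 8
Reactants: 17 ethyl (2Z)-2-(2-{[4-(benzyloxy)-3-methoxyphenyl]methoxy}-4-bromo-6-methoxyphenyl)-3-hydroxyprop-2-enoate
Product: 18 ethyl 2-(2-{[4-(benzyloxy)-3-methoxyphenyl]methoxy}-4-bromo-6-methoxyphenyl)-2-diazoacetate
Conditions: 4-acetamidobenzenesulfonyl azide (1.2 equiv), Et3N, MeCN, 0 °C to rt
Reagents that add atoms: 4-acetamidobenzenesulfonyl azide, CC(=O)Nc1ccc(cc1)S(=O)(=O)N=[N+]=[N-]
Why: Regitz deformylative diazo transfer, in which the formyl group activates the α-carbon towards the sulfonyl azide and leaves as the N-formyl sulfonamide, gives the aryldiazoacetate.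

Step 9
Reactants: 18 ethyl 2-(2-{[4-(benzyloxy)-3-methoxyphenyl]methoxy}-4-bromo-6-methoxyphenyl)-2-diazoacetate
Product: 19 ethyl (2S,3R)-2-[4-(benzyloxy)-3-methoxyphenyl]-6-bromo-4-methoxy-2,3-dihydro-1-benzofuran-3-carboxylate (cis)
Conditions: Rh2(PTTL)4 (1 mol%, enantiomer giving the (2S,3R) product), toluene, −60 °C
Reagents that add atoms: none
Why: Intramolecular 1,5 C–H insertion of the donor/acceptor dirhodium carbenoid into the oxygen-activated benzylic CH2 closes the dihydrofuran ring, the chiral carboxylate ligands choosing the enantiotopic C–H bond and so setting C2, and the concerted insertion delivering the cis-2,3 ester.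

Step 10
Reactants: 19 ethyl (2S,3R)-2-[4-(benzyloxy)-3-methoxyphenyl]-6-bromo-4-methoxy-2,3-dihydro-1-benzofuran-3-carboxylate (cis)
Product: 20 ethyl (2S,3S)-2-[4-(benzyloxy)-3-methoxyphenyl]-6-bromo-4-methoxy-2,3-dihydro-1-benzofuran-3-carboxylate (trans)
Conditions: NaOEt (0.2 equiv), EtOH, rt
Reagents that add atoms: none
Why: Thermodynamic epimerisation through the ester enolate inverts only C3 and should give the trans-2,3 isomer while C2 keeps its configuration.

Step 11
Reactants: 20 ethyl (2S,3S)-2-[4-(benzyloxy)-3-methoxyphenyl]-6-bromo-4-methoxy-2,3-dihydro-1-benzofuran-3-carboxylate (trans)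
Product: 21 [(2S,3R)-2-[4-(benzyloxy)-3-methoxyphenyl]-6-bromo-4-methoxy-2,3-dihydro-1-benzofuran-3-yl]methanol
Conditions: i-Bu2AlH (2.5 equiv), CH2Cl2, −78 to 0 °C; aq. KNaC4H4O6 (potassium sodium tartrate)
Reagents that add atoms: none
Why: Hydride reduction of the ester to the primary alcohol at low temperature leaves the aryl bromide, the benzylic ring C–O bond and both stereocentres untouched.

Step 12
Reactants: 21 [(2S,3R)-2-[4-(benzyloxy)-3-methoxyphenyl]-6-bromo-4-methoxy-2,3-dihydro-1-benzofuran-3-yl]methanol
Product: 22 {[(2S,3R)-2-[4-(benzyloxy)-3-methoxyphenyl]-6-bromo-4-methoxy-2,3-dihydro-1-benzofuran-3-yl]methoxy}(tert-butyl)dimethylsilane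
Conditions: tert-butyl(chloro)dimethylsilane, imidazole, DMF, rt
Reagents that add atoms: tert-butyl(chloro)dimethylsilane, CC(C)(C)[Si](C)(C)Cl
Why: Silylation masks the primary alcohol against nickel-mediated C–O coupling and boronate exchange in the key step, and the silyl ether is removed by the fluoride step that follows.

Step 13
Reactants: 11 {(R)-[3-(benzyloxy)-4-methoxyphenyl][(5S)-2-hydroxy-5,6-dihydro-2H-1,2-oxaborinin-5-yl]methoxy}acetic acid (1.3 equiv); 22 {[(2S,3R)-2-[4-(benzyloxy)-3-methoxyphenyl]-6-bromo-4-methoxy-2,3-dihydro-1-benzofuran-3-yl]methoxy}(tert-butyl)dimethylsilane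
Product: 23 cis-fused benzylic boronic hemiester: (2R,3S,4S)-2-[3-(benzyloxy)-4-methoxyphenyl]tetrahydrofuran fused at C3–C4 to a 2-hydroxy-1,2-oxaborinane (ring O on the C3 CH2, B on the carbon attached to C4), the boron-bearing carbon carrying the (2S,3R)-dihydrobenzofuran-6-yl group of 22; expected as both epimers at that carbon
Conditions: Ir[dF(CF3)ppy]2(dtbbpy)PF6 (2 mol%), NiCl2·glyme (10 mol%), dtbbpy (10 mol%), Cs2CO3 (1.5 equiv), DMA, blue LEDs (450 nm), rt
Reagents that add atoms: none
Why: Proposed new method: the photoexcited trivalent iridium complex oxidises the caesium carboxylate of 11, loss of CO2 gives the alkoxymethyl radical on O1, this radical adds to the β-carbon (C4) of the ring alkenylboronate, and the α-boryl radical so formed is captured by the arylnickel species generated from 22 and zerovalent nickel, reductive elimination then forming the aryl–CH bond while the reduced iridium complex returns nickel to its low-valent state. The closest known reaction type is the three-component decarboxylative conjunctive cross-coupling of α-oxy acids, vinylboronic esters and aryl halides under iridium/nickel metallaphotoredox catalysis, together with reductive cyclisations of alkoxymethyl radicals onto alkenes; what has not been shown is the intramolecular radical addition to a ring alkenylboronic hemiester followed by nickel capture of a secondary ring α-boryl radical. The tetrahydrofuran closes in the 5-exo-trig mode. The new stereocentre C4 is under substrate control from C3: the three-atom O1–CH2 tether can reach C4 only on the face that gives a cis-fused furo-oxaborinane, which is the 3,4-cis relationship, while C2 and C3 pass through unchanged and the boron-bearing carbon, later a CH2, needs no control. The step needs ring closure ahead of nickel capture of the first radical and attack at C4 instead of the boron-bearing carbon: the first should be secured by the speed of a polarity-matched 5-exo closure of a nucleophilic α-oxy radical onto an electron-poor alkenylboronate at low nickel loading, the second by the 5-exo geometry and the α-boryl stabilisation of the product radical.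

Step 14
Reactants: 23 cis-fused benzylic boronic hemiester
Product: 24 [(2R,3S,4S)-2-[3-(benzyloxy)-4-methoxyphenyl]-4-{[(2S,3R)-2-[4-(benzyloxy)-3-methoxyphenyl]-3-(hydroxymethyl)-4-methoxy-2,3-dihydro-1-benzofuran-6-yl]methyl}oxolan-3-yl]methanol
Conditions: Bu4NF·3H2O (5 equiv), THF, 50 °C
Reagents that add atoms: none
Why: Fluoride/water-promoted protodeboronation of the benzylic boronic hemiester through its fluoroborate replaces boron by hydrogen (the benzylic carbon becomes the CH2 link and is no longer a stereocentre) and frees the hydroxymethyl oxygen, while the same reagent cleaves the silyl ether.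

Step 15
Reactants: 24 dibenzyl ether of the target
Product: 25 CNP0242386.1, 4-[(2S,3R)-6-{[(3S,4S,5R)-5-(3-hydroxy-4-methoxyphenyl)-4-(hydroxymethyl)oxolan-3-yl]methyl}-3-(hydroxymethyl)-4-methoxy-2,3-dihydro-1-benzofuran-2-yl]-2-methoxyphenol
Conditions: H2 (1 atm), 10% Pd/C, EtOAc, rt, short contact time
Reagents that add atoms: none
Why: Catalytic hydrogenolysis of the two aryl benzyl ethers under neutral conditions should leave the slower-reacting ring benzylic C–O bonds and all five stereocentres intact.

**Compound list**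

1 | 3-(benzyloxy)-4-methoxybenzaldehyde | COc1ccc(C=O)cc1OCc1ccccc1 | starting material
2 | 4-ethenyl-1,3-dioxolan-2-one (racemic) | C=CC1COC(=O)O1 | starting material
3 | (1R,2S)-1-[3-(benzyloxy)-4-methoxyphenyl]-2-ethenylpropane-1,3-diol | COc1ccc([C@H](O)[C@H](CO)C=C)cc1OCc1ccccc1 | intermediate
4 | (1R,2S)-1-[3-(benzyloxy)-4-methoxyphenyl]-2-{[bis(4-methoxyphenyl)(phenyl)methoxy]methyl}but-3-en-1-ol | COc1ccc([C@H](O)[C@H](COC(c2ccccc2)(c2ccc(OC)cc2)c2ccc(OC)cc2)C=C)cc1OCc1ccccc1 | intermediate
5 | bromoacetic acid | OC(=O)CBr | starting material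
6 | {[(1R,2S)-1-[3-(benzyloxy)-4-methoxyphenyl]-2-{[bis(4-methoxyphenyl)(phenyl)methoxy]methyl}but-3-en-1-yl]oxy}acetic acid (not isolated) | COc1ccc([C@H](OCC(=O)O)[C@H](COC(c2ccccc2)(c2ccc(OC)cc2)c2ccc(OC)cc2)C=C)cc1OCc1ccccc1 | intermediate
7 | {[(1R,2S)-1-[3-(benzyloxy)-4-methoxyphenyl]-2-(hydroxymethyl)but-3-en-1-yl]oxy}acetic acid | COc1ccc([C@H](OCC(=O)O)[C@H](CO)C=C)cc1OCc1ccccc1 | intermediate
8 | dibutyl ethenylboronate | C=CB(OCCCC)OCCCC | starting material
9 | butyl (2S,3R)-3-[3-(benzyloxy)-4-methoxyphenyl]-3-(carboxymethoxy)-2-ethenylpropyl ethenylboronate (not isolated) | COc1ccc([C@H](OCC(=O)O)[C@H](COB(OCCCC)C=C)C=C)cc1OCc1ccccc1 | intermediate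
10 | {(R)-[3-(benzyloxy)-4-methoxyphenyl][(5S)-2-butoxy-5,6-dihydro-2H-1,2-oxaborinin-5-yl]methoxy}acetic acid (not isolated) | COc1ccc([C@H](OCC(=O)O)[C@@H]2COB(OCCCC)C=C2)cc1OCc1ccccc1 | intermediate
11 | {(R)-[3-(benzyloxy)-4-methoxyphenyl][(5S)-2-hydroxy-5,6-dihydro-2H-1,2-oxaborinin-5-yl]methoxy}acetic acid | COc1ccc([C@H](OCC(=O)O)[C@@H]2COB(O)C=C2)cc1OCc1ccccc1 | intermediate
12 | 4-bromo-2,6-dimethoxybenzaldehyde | COc1cc(Br)cc(OC)c1C=O | starting material
13 | 4-bromo-2-hydroxy-6-methoxybenzaldehyde | COc1cc(Br)cc(O)c1C=O | intermediate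
14 | [4-(benzyloxy)-3-methoxyphenyl]methanol | COc1cc(CO)ccc1OCc1ccccc1 | starting material
15 | 2-{[4-(benzyloxy)-3-methoxyphenyl]methoxy}-4-bromo-6-methoxybenzaldehyde | COc1cc(Br)cc(OCc2ccc(OCc3ccccc3)c(OC)c2)c1C=O | intermediate
16 | ethyl diazoacetate | CCOC(=O)C=[N+]=[N-] | starting material
17 | ethyl (2Z)-2-(2-{[4-(benzyloxy)-3-methoxyphenyl]methoxy}-4-bromo-6-methoxyphenyl)-3-hydroxyprop-2-enoate | CCOC(=O)/C(=C\O)c1c(OC)cc(Br)cc1OCc1ccc(OCc2ccccc2)c(OC)c1 | intermediate
18 | ethyl 2-(2-{[4-(benzyloxy)-3-methoxyphenyl]methoxy}-4-bromo-6-methoxyphenyl)-2-diazoacetate | CCOC(=O)C(=[N+]=[N-])c1c(OC)cc(Br)cc1OCc1ccc(OCc2ccccc2)c(OC)c1 | intermediate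
19 | ethyl (2S,3R)-2-[4-(benzyloxy)-3-methoxyphenyl]-6-bromo-4-methoxy-2,3-dihydro-1-benzofuran-3-carboxylate (cis) | Brc1cc(OC)c2c(c1)O[C@H](c1ccc(OCc3ccccc3)c(OC)c1)[C@@H]2C(=O)OCC | intermediate
20 | ethyl (2S,3S)-2-[4-(benzyloxy)-3-methoxyphenyl]-6-bromo-4-methoxy-2,3-dihydro-1-benzofuran-3-carboxylate (trans) | Brc1cc(OC)c2c(c1)O[C@H](c1ccc(OCc3ccccc3)c(OC)c1)[C@H]2C(=O)OCC | intermediate
21 | [(2S,3R)-2-[4-(benzyloxy)-3-methoxyphenyl]-6-bromo-4-methoxy-2,3-dihydro-1-benzofuran-3-yl]methanol | Brc1cc(OC)c2c(c1)O[C@H](c1ccc(OCc3ccccc3)c(OC)c1)[C@H]2CO | intermediate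
22 | {[(2S,3R)-2-[4-(benzyloxy)-3-methoxyphenyl]-6-bromo-4-methoxy-2,3-dihydro-1-benzofuran-3-yl]methoxy}(tert-butyl)dimethylsilane | Brc1cc(OC)c2c(c1)O[C@H](c1ccc(OCc3ccccc3)c(OC)c1)[C@H]2CO[Si](C)(C)C(C)(C)C | intermediate
23 | cis-fused benzylic boronic hemiester (tetrahydrofuran C2 R, C3 S, C4 S; boron-bearing carbon unspecified) | COc1ccc([C@@H]2OC[C@@H]3[C@H]2COB(O)C3c2cc(OC)c3c(c2)O[C@H](c2ccc(OCc4ccccc4)c(OC)c2)[C@H]3CO[Si](C)(C)C(C)(C)C)cc1OCc1ccccc1 | intermediate
24 | [(2R,3S,4S)-2-[3-(benzyloxy)-4-methoxyphenyl]-4-{[(2S,3R)-2-[4-(benzyloxy)-3-methoxyphenyl]-3-(hydroxymethyl)-4-methoxy-2,3-dihydro-1-benzofuran-6-yl]methyl}oxolan-3-yl]methanol | COc1ccc([C@@H]2OC[C@@H](Cc3cc(OC)c4c(c3)O[C@H](c3ccc(OCc5ccccc5)c(OC)c3)[C@H]4CO)[C@H]2CO)cc1OCc1ccccc1 | intermediate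
25 | CNP0242386.1 | COc1ccc([C@@H]2OC[C@@H](Cc3cc(OC)c4c(c3)O[C@H](c3ccc(O)c(OC)c3)[C@H]4CO)[C@H]2CO)cc1O | target

**Totals and risks**

Total step count: 15. Longest linear sequence: 11 steps (steps 5 to 15).

Steps most likely to fail:

1. Step 13 (carries the label). Failure process: nickel takes up the alkoxymethyl radical or the alkenylboron group before ring closure (direct decarboxylative arylation, C(sp2)–B arylation), or the α-boryl radical is reduced and protonated instead of arylated. The fallback uses known chemistry, sets out from 11 and returns at 24. Nickel is left out and 11 is irradiated with the same iridium photocatalyst (Cs2CO3, DMF, blue LEDs); this is a decarboxylative radical addition to an alkenylboronic ester run intramolecularly, in which the α-boryl radical is reduced and protonated, and it should give the cis-fused primary alkylboronic hemiester F1. A B-alkyl Suzuki–Miyaura coupling of F1 with 22 (Pd(OAc)2, RuPhos, K2CO3, toluene/H2O, 85 °C) should give the silyl ether of the coupled product F2, and Bu4NF in THF removes the silyl group to reach 24.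

2. Step 7. Failure process: acid-induced loss of the 4-(benzyloxy)-3-methoxybenzyl group, by ionisation or by closure of the ether oxygen onto the formyl carbon to a benzofuran. The fallback runs under basic conditions from 15 to 18. CCl3CO2Na/CCl3CO2H in DMF adds trichloromethanide to the aldehyde to give the trichloromethyl carbinol F3; Jocic-type reductive homologation (NaBH4, NaOH, t-BuOH, 55 °C) gives the arylacetic acid F4; EtI/K2CO3 in DMF gives the ethyl arylacetate F5; Regitz diazo transfer (4-acetamidobenzenesulfonyl azide, DBU, MeCN) gives 18.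

3. Step 4. Failure process: the free carboxylic acid competes for boron (acyloxyboranes) or deactivates the ruthenium carbene, so that boronate exchange or ring closure stalls. The fallback runs from 7 to 11. The acid is first masked (Me3SiCHN2, MeOH/toluene) as the methyl ester F6; the boron-tethered metathesis with 8 is run on this neutral hydroxy ester to give the cyclic boronic hemiester methyl ester F7; LiOH in THF/H2O followed by acidification to pH 4, at which the six-membered hemiester should re-close, returns 11.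

Further compounds
F1 | step 13 | cis-fused primary alkylboronic hemiester: (2R,3S,4S)-2-[3-(benzyloxy)-4-methoxyphenyl]tetrahydrofuran fused at C3–C4 to 2-hydroxy-1,2-oxaborinane | COc1ccc([C@@H]2OC[C@@H]3[C@H]2COB(O)C3)cc1OCc1ccccc1
F2 | step 13 | tert-butyldimethylsilyl ether of 24 at the dihydrobenzofuran CH2OH | COc1ccc([C@@H]2OC[C@@H](Cc3cc(OC)c4c(c3)O[C@H](c3ccc(OCc5ccccc5)c(OC)c3)[C@H]4CO[Si](C)(C)C(C)(C)C)[C@H]2CO)cc1OCc1ccccc1
F3 | step 7 | 1-(2-{[4-(benzyloxy)-3-methoxyphenyl]methoxy}-4-bromo-6-methoxyphenyl)-2,2,2-trichloroethanol (racemic) | COc1cc(Br)cc(OCc2ccc(OCc3ccccc3)c(OC)c2)c1C(O)C(Cl)(Cl)Cl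
F4 | step 7 | (2-{[4-(benzyloxy)-3-methoxyphenyl]methoxy}-4-bromo-6-methoxyphenyl)acetic acid | COc1cc(Br)cc(OCc2ccc(OCc3ccccc3)c(OC)c2)c1CC(=O)O
F5 | step 7 | ethyl (2-{[4-(benzyloxy)-3-methoxyphenyl]methoxy}-4-bromo-6-methoxyphenyl)acetate | CCOC(=O)Cc1c(OC)cc(Br)cc1OCc1ccc(OCc2ccccc2)c(OC)c1
F6 | step 4 | methyl {[(1R,2S)-1-[3-(benzyloxy)-4-methoxyphenyl]-2-(hydroxymethyl)but-3-en-1-yl]oxy}acetate | COc1ccc([C@H](OCC(=O)OC)[C@H](CO)C=C)cc1OCc1ccccc1
F7 | step 4 | methyl {(R)-[3-(benzyloxy)-4-methoxyphenyl][(5S)-2-hydroxy-5,6-dihydro-2H-1,2-oxaborinin-5-yl]methoxy}acetate | COc1ccc([C@H](OCC(=O)OC)[C@@H]2COB(O)C=C2)cc1OCc1ccccc1
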